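**Assumption (one line):** locants C1–C20 are the verticillane-type positions of the target (C1 ring-junction CH, C4 exo-methylene carbon, C6 CH–OAc, C7=C8, C10 CH–O, C11=C12, C15 CMe2, C18 lactone C=O); the (R,R) antipode of the bis-phosphoramide catalyst is taken as Re-face selective (needed for C10) and the (S,S) antipode as Si-face selective (needed for C6) – if the sense is the opposite, the two antipodes are exchanged.

## Retrosynthetic overview

1. 24 ⇒ 23: the lactone C=O comes last, by oxidising C18H2 of a C10–O–C18 2,5-dihydrofuran; C4=C20 comes from the C4 ketone 22.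
2. 22 ⇒ acyclic ynone 20: both carbocycles are formed in one cation–olefin cascade in the order of the geranylgeranyl → cembrenyl → verticillenyl cation sequence. First the C1–C2 bond (14-membered ring, C15 cation), then the C11–C15 bond (cyclohexene, which leaves the 12-membered ring), ended by loss of Me3Si+ from C11; C10 controls C1.
3. 20 ⇒ enal 15 + alkynyl methyl ketone 16 (aldol, sets C6); 15 ⇒ enal 8 + senecioate dienolate 10 (vinylogous aldol, sets C10 and the 7E olefin).
4. 8 ⇒ 1 + 2 (anti-carbomagnesiation fixes the C11=C12 geometry and puts silicon on C11).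
5. Ring order: dihydrofuran (step 7) → 14-membered ring → cyclohexene (both in step 14) → lactone carbonyl (step 17).

## Route

Step 1
Reactants: 1 3-(trimethylsilyl)prop-2-yn-1-ol; 2 5-bromo-2-methylpent-2-ene
Product: 5 (2Z)-3-iodo-2-(4-methylpent-3-en-1-yl)-3-(trimethylsilyl)prop-2-en-1-ol, via (4-methylpent-3-en-1-yl)magnesium bromide 3 (not isolated), via cyclic alkenylmagnesium alkoxide 4 (not isolated)
Conditions: 2 (2.5 equiv), Mg, THF, rt; add to 1, CuI (10 mol %), Et2O, 0 °C → reflux; then I2, THF, −40 → 0 °C; aq. Na2S2O3/NH4Cl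
Reagents that add atoms: iodine, II
Why: alkoxide-directed, CuI-catalysed anti-carbomagnesiation of the silyl alkyne (Duboudin–Jousseaume type) puts the homoprenyl group on C12 and magnesium on the silicon-bearing C11 inside a five-membered chelate, so iodinolysis with retention leaves iodine (the later C10 position) cis to C18H2OH.

Step 2
Reactants: 5 (2Z)-3-iodo-2-(4-methylpent-3-en-1-yl)-3-(trimethylsilyl)prop-2-en-1-ol
Product: 6 tert-butyl{[(2Z)-3-iodo-2-(4-methylpent-3-en-1-yl)-3-(trimethylsilyl)prop-2-en-1-yl]oxy}dimethylsilane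
Conditions: TBSCl, imidazole, DMF, rt
Reagents that add atoms: tert-butyldimethylsilyl chloride, CC(C)(C)[Si](C)(C)Cl
Why: imidazole-promoted silylation masks the primary alcohol so that the alkenyl iodide can be lithiated.

Step 3
Reactants: 6 tert-butyl{[(2Z)-3-iodo-2-(4-methylpent-3-en-1-yl)-3-(trimethylsilyl)prop-2-en-1-yl]oxy}dimethylsilane
Product: 8 (2E)-3-{[(tert-butyldimethylsilyl)oxy]methyl}-7-methyl-2-(trimethylsilyl)octa-2,6-dienal, via α-silyl alkenyllithium 7 (not isolated)
Conditions: tBuLi (2.1 equiv), Et2O, −78 °C; DMF, −78 → 0 °C; H2O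
Reagents that add atoms: N,N-dimethylformamide, CN(C)C=O
Why: iodine–lithium exchange with retention of olefin geometry and formylation with DMF (Bouveault-type) give the enal with CHO (C10) cis to CH2OTBS (C18).

Step 4
Reactants: 9 ethyl 3-methylbut-2-enoate
Product: 10 tert-butyl[(1-ethoxy-3-methylbuta-1,3-dien-1-yl)oxy]dimethylsilane
Conditions: LiN(iPr)2, THF–DMPU, −78 °C; TBSCl
Reagents that add atoms: tert-butyldimethylsilyl chloride, CC(C)(C)[Si](C)(C)Cl
Why: γ-deprotonation of the senecioate and O-silylation give the silyl dienolate (vinylogous silyl ketene acetal) used as the C6–C9 nucleophile.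

Step 5
Reactants: 8 (2E)-3-{[(tert-butyldimethylsilyl)oxy]methyl}-7-methyl-2-(trimethylsilyl)octa-2,6-dienal; 10 tert-butyl[(1-ethoxy-3-methylbuta-1,3-dien-1-yl)oxy]dimethylsilane
Product: 11 ethyl (2E,5R,6E)-7-{[(tert-butyldimethylsilyl)oxy]methyl}-5-hydroxy-3,11-dimethyl-6-(trimethylsilyl)dodeca-2,6,10-trienoate
Conditions: SiCl4 (1.1 equiv), 1,5-bis{methyl[(R)-3,5-dimethyl-4-oxido-3,5-dihydro-4H-dinaphtho[2,1-d:1',2'-f][1,3,2]diazaphosphepin-4-yl]amino}pentane (5 mol %), iPr2NEt (10 mol %), CH2Cl2, −78 °C; aq. KF/NaHCO3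
Reagents that add atoms: none
Why: the Lewis-base-activated SiCl4 vinylogous Mukaiyama aldol (Denmark) is γ- and E-selective for this dienolate, and the chiral trichlorosilyl cation directs Re-face attack on the enal, which sets C10 (R) and the 7E trisubstituted olefin.

Step 6
Reactants: 11 ethyl (2E,5R,6E)-7-{[(tert-butyldimethylsilyl)oxy]methyl}-5-hydroxy-3,11-dimethyl-6-(trimethylsilyl)dodeca-2,6,10-trienoate
Product: 12 ethyl (2E,5R,6E)-5-hydroxy-7-(hydroxymethyl)-3,11-dimethyl-6-(trimethylsilyl)dodeca-2,6,10-trienoate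
Conditions: HF·pyridine, pyridine, THF, 0 °C
Reagents that add atoms: none
Why: buffered fluoride desilylation cleaves the primary TBS ether and leaves the alkenyl–SiMe3 bond and C10 untouched.

Step 7
Reactants: 12 ethyl (2E,5R,6E)-5-hydroxy-7-(hydroxymethyl)-3,11-dimethyl-6-(trimethylsilyl)dodeca-2,6,10-trienoate
Product: 13 ethyl (2E)-3-methyl-4-[(2R)-4-(4-methylpent-3-en-1-yl)-3-(trimethylsilyl)-2,5-dihydrofuran-2-yl]but-2-enoate
Conditions: PPh3, DIAD, THF, 0 °C → rt
Reagents that add atoms: none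
Why: Mitsunobu cyclodehydration activates the less hindered primary C18–OH, which is displaced by the C10 hydroxyl (5-exo-tet etherification), so the C10–O bond and its configuration are not touched and the (Z)-ene-1,4-diol becomes the compact 2,5-dihydrofuran.

Step 8
Reactants: 13 ethyl (2E)-3-methyl-4-[(2R)-4-(4-methylpent-3-en-1-yl)-3-(trimethylsilyl)-2,5-dihydrofuran-2-yl]but-2-enoate
Product: 14 (2E)-3-methyl-4-[(2R)-4-(4-methylpent-3-en-1-yl)-3-(trimethylsilyl)-2,5-dihydrofuran-2-yl]but-2-en-1-ol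
Conditions: iBu2AlH (2.5 equiv), CH2Cl2, −78 °C; aq. KNaC4H4O6
Reagents that add atoms: none
Why: 1,2-reduction of the enoate with iBu2AlH gives the allylic alcohol without touching the olefins or the ether.

Step 9
Reactants: 14 (2E)-3-methyl-4-[(2R)-4-(4-methylpent-3-en-1-yl)-3-(trimethylsilyl)-2,5-dihydrofuran-2-yl]but-2-en-1-ol
Product: 15 (2E)-3-methyl-4-[(2R)-4-(4-methylpent-3-en-1-yl)-3-(trimethylsilyl)-2,5-dihydrofuran-2-yl]but-2-enal
Conditions: Dess–Martin periodinane, NaHCO3, CH2Cl2, 0 °C → rt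
Reagents that add atoms: none
Why: Dess–Martin oxidation is neutral, so the E-enal forms without olefin isomerisation and without aromatising the dihydrofuran.

Step 10
Reactants: 16 4-(trimethylsilyl)but-3-yn-2-one
Product: 17 trimethyl{[4-(trimethylsilyl)but-1-en-3-yn-2-yl]oxy}silane
Conditions: TMSOTf, Et3N, Et2O, 0 °C
Reagents that add atoms: trimethylsilyl trifluoromethanesulfonate, C[Si](C)(C)OS(=O)(=O)C(F)(F)F
Why: soft enolisation and O-silylation of the methyl ketone give the silyl enol ether; the C-silyl group shields the ynone from amine addition.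

Step 11
Reactants: 15 (2E)-3-methyl-4-[(2R)-4-(4-methylpent-3-en-1-yl)-3-(trimethylsilyl)-2,5-dihydrofuran-2-yl]but-2-enal; 17 trimethyl{[4-(trimethylsilyl)but-1-en-3-yn-2-yl]oxy}silane
Product: 18 (5S,6E)-5-hydroxy-7-methyl-8-[(2R)-4-(4-methylpent-3-en-1-yl)-3-(trimethylsilyl)-2,5-dihydrofuran-2-yl]-1-(trimethylsilyl)oct-6-en-1-yn-3-one
Conditions: SiCl4 (1.1 equiv), 1,5-bis{methyl[(S)-3,5-dimethyl-4-oxido-3,5-dihydro-4H-dinaphtho[2,1-d:1',2'-f][1,3,2]diazaphosphepin-4-yl]amino}pentane (5 mol %), iPr2NEt (10 mol %), CH2Cl2, −78 °C; aq. KF/NaHCO3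
Reagents that add atoms: none
Why: the Denmark Mukaiyama aldol of a methyl ketone enol silane with an enal is catalyst-controlled (Si-face attack), which sets C6 (S); the minor C6 epimer is a diastereomer and is removed by chromatography.

Step 12
Reactants: 18 (5S,6E)-5-hydroxy-7-methyl-8-[(2R)-4-(4-methylpent-3-en-1-yl)-3-(trimethylsilyl)-2,5-dihydrofuran-2-yl]-1-(trimethylsilyl)oct-6-en-1-yn-3-one
Product: 19 (5S,6E)-7-methyl-8-[(2R)-4-(4-methylpent-3-en-1-yl)-3-(trimethylsilyl)-2,5-dihydrofuran-2-yl]-3-oxo-1-(trimethylsilyl)oct-6-en-1-yn-5-yl acetate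
Conditions: Ac2O, pyridine, 4-(dimethylamino)pyridine (5 mol %), CH2Cl2, 0 °C
Reagents that add atoms: acetic anhydride, CC(=O)OC(C)=O
Why: acylation installs the C6 acetate of the target early, which also blocks 6-endo oxa-Michael closure of the hydroxy ynone and lowers the nucleophilicity of C7=C8.

Step 13
Reactants: 19 (5S,6E)-7-methyl-8-[(2R)-4-(4-methylpent-3-en-1-yl)-3-(trimethylsilyl)-2,5-dihydrofuran-2-yl]-3-oxo-1-(trimethylsilyl)oct-6-en-1-yn-5-yl acetate
Product: 20 (5S,6E)-7-methyl-8-[(2R)-4-(4-methylpent-3-en-1-yl)-3-(trimethylsilyl)-2,5-dihydrofuran-2-yl]-3-oxooct-6-en-1-yn-5-yl acetate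
Conditions: AgNO3 (20 mol %), acetone–H2O, rt, dark
Reagents that add atoms: none
Why: AgNO3-catalysed protiodesilylation (through the silver acetylide) cleaves only the alkynyl–Si bond and frees the terminal ynone under neutral conditions that spare the acetate and the alkenylsilane.

Step 14
Reactants: 20 (5S,6E)-7-methyl-8-[(2R)-4-(4-methylpent-3-en-1-yl)-3-(trimethylsilyl)-2,5-dihydrofuran-2-yl]-3-oxooct-6-en-1-yn-5-yl acetate
Product: 21 (1S,2Z,6S,7E,10R)-6-acetoxy-10,18-epoxy-20-norverticilla-2,7,11-trien-4-one (2Z shown; any 2E isomer is carried on, the olefin is removed in step 15)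
Conditions: EtAlCl2 (3 equiv), CH2Cl2, 1 mM (slow addition of 20), −78 → −20 °C; aq. NaHCO3
Reagents that add atoms: none
Why: Proposed new method: the EtAlCl2-bound terminal ynone is a persistent, linear electrophile that cannot close a six-membered ring onto C7=C8 (this would need a cyclic allenolate); its β-carbon C2 is attacked by the C1=C15 isopropylidene group (14-membered ring, tertiary C15 cation as in the cembrenyl cation), C15 is captured at C11 by the alkenylsilane (six-membered ring, β-silyl cation at C12) and loss of Me3Si+ restores C11=C12 exactly where the target has it; C1 is set relative to C10 because the C15–C11 bond can only form when the C2 and C9 arms lie on the same face of the new cyclohexene, the mismatched adduct reverting or ending as the monocyclic ene product; the closest known chemistry is the Lewis-acid ene and [2+2] reactions of alkynyl ketones and propiolates with alkenes, the SnCl4 acyl-cation macrocyclisation of geranylgeranoyl chloride and alkenylsilane-terminated cation–olefin cyclisations.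

Step 15
Reactants: 21 (1S,2Z,6S,7E,10R)-6-acetoxy-10,18-epoxy-20-norverticilla-2,7,11-trien-4-one
Product: 22 (1S,6S,7E,10R)-6-acetoxy-10,18-epoxy-20-norverticilla-7,11-dien-4-one
Conditions: [(Ph3P)CuH]6 (0.5 equiv), wet benzene, rt
Reagents that add atoms: none
Why: Stryker conjugate reduction removes only the enone C2=C3 (either geometry); the copper enolate lies on the C3 side, away from the C6 acetate, so no β-elimination occurs and C1 stays fixed.

Step 16
Reactants: 22 (1S,6S,7E,10R)-6-acetoxy-10,18-epoxy-20-norverticilla-7,11-dien-4-one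
Product: 23 (1R,6S,7E,10R)-6-acetoxy-10,18-epoxyverticilla-4(20),7,11-triene
Conditions: Zn, CH2Br2, TiCl4, THF–CH2Cl2, 0 °C → rt
Reagents that add atoms: dibromomethane, BrCBr
Why: Takai–Lombardo methylenation is non-basic and ketone-selective, so the β-acetoxy ketone becomes the C4=C20 exo-methylene without elimination or attack on the acetate.

Step 17
Reactants: 23 (1R,6S,7E,10R)-6-acetoxy-10,18-epoxyverticilla-4(20),7,11-triene
Product: 24 (1R,6S,7E,10R)-6-acetoxyverticilla-4(20),7,11-trien-18,10-olide (target)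
Conditions: [C5H5NH][CrO3Cl] (pyridinium chlorochromate, 4 equiv), pyridine, CH2Cl2, 40 °C
Reagents that add atoms: pyridinium chlorochromate, [O-][Cr](=O)(=O)Cl.c1cc[nH+]cc1
Why: chromate oxidation of the doubly activated (allylic and α-oxy) C18H2 of the 2,5-dihydrofuran gives the butenolide, as in the oxidation of cyclic allyl ethers to unsaturated lactones; the CH2 reacts in preference to the hindered C10 methine and no stereocentre is touched.

## Compound list

1 | 3-(trimethylsilyl)prop-2-yn-1-ol | C[Si](C)(C)C#CCO | starting material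
2 | 5-bromo-2-methylpent-2-ene | CC(C)=CCCBr | starting material
3 | (4-methylpent-3-en-1-yl)magnesium bromide | CC(C)=CCC[Mg]Br | intermediate (not isolated)
4 | cyclic alkenylmagnesium alkoxide (five-membered O–Mg–C11 chelate; SiMe3 on C11, homoprenyl on C12) | CC(C)=CCCC1=C([Si](C)(C)C)[Mg]OC1 | intermediate (not isolated)
5 | (2Z)-3-iodo-2-(4-methylpent-3-en-1-yl)-3-(trimethylsilyl)prop-2-en-1-ol | OC/C(CCC=C(C)C)=C(\I)[Si](C)(C)C | intermediate
6 | tert-butyl{[(2Z)-3-iodo-2-(4-methylpent-3-en-1-yl)-3-(trimethylsilyl)prop-2-en-1-yl]oxy}dimethylsilane | CC(C)(C)[Si](C)(C)OC/C(CCC=C(C)C)=C(\I)[Si](C)(C)C | intermediate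
7 | [(1E)-3-[(tert-butyldimethylsilyl)oxy]-2-(4-methylpent-3-en-1-yl)-1-(trimethylsilyl)prop-1-en-1-yl]lithium | CC(C)(C)[Si](C)(C)OC/C(CCC=C(C)C)=C(\[Li])[Si](C)(C)C | intermediate (not isolated)
8 | (2E)-3-{[(tert-butyldimethylsilyl)oxy]methyl}-7-methyl-2-(trimethylsilyl)octa-2,6-dienal | CC(C)(C)[Si](C)(C)OC/C(CCC=C(C)C)=C(\C=O)[Si](C)(C)C | intermediate
9 | ethyl 3-methylbut-2-enoate | CCOC(=O)C=C(C)C | starting material
10 | tert-butyl[(1-ethoxy-3-methylbuta-1,3-dien-1-yl)oxy]dimethylsilane (ketene-acetal geometry not relevant) | C=C(C)C=C(OCC)O[Si](C)(C)C(C)(C)C | intermediate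
11 | ethyl (2E,5R,6E)-7-{[(tert-butyldimethylsilyl)oxy]methyl}-5-hydroxy-3,11-dimethyl-6-(trimethylsilyl)dodeca-2,6,10-trienoate | CC(C)(C)[Si](C)(C)OC/C(CCC=C(C)C)=C(\[C@@H](C/C(C)=C/C(=O)OCC)O)[Si](C)(C)C | intermediate
12 | ethyl (2E,5R,6E)-5-hydroxy-7-(hydroxymethyl)-3,11-dimethyl-6-(trimethylsilyl)dodeca-2,6,10-trienoate | OC/C(CCC=C(C)C)=C(\[C@@H](C/C(C)=C/C(=O)OCC)O)[Si](C)(C)C | intermediate
13 | ethyl (2E)-3-methyl-4-[(2R)-4-(4-methylpent-3-en-1-yl)-3-(trimethylsilyl)-2,5-dihydrofuran-2-yl]but-2-enoate | CC(C)=CCCC1=C([C@@H](C/C(C)=C/C(=O)OCC)OC1)[Si](C)(C)C | intermediate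
14 | (2E)-3-methyl-4-[(2R)-4-(4-methylpent-3-en-1-yl)-3-(trimethylsilyl)-2,5-dihydrofuran-2-yl]but-2-en-1-ol | CC(C)=CCCC1=C([C@@H](C/C(C)=C/CO)OC1)[Si](C)(C)C | intermediate
15 | (2E)-3-methyl-4-[(2R)-4-(4-methylpent-3-en-1-yl)-3-(trimethylsilyl)-2,5-dihydrofuran-2-yl]but-2-enal | CC(C)=CCCC1=C([C@@H](C/C(C)=C/C=O)OC1)[Si](C)(C)C | intermediate
16 | 4-(trimethylsilyl)but-3-yn-2-one | CC(=O)C#C[Si](C)(C)C | starting material
17 | trimethyl{[4-(trimethylsilyl)but-1-en-3-yn-2-yl]oxy}silane | C=C(O[Si](C)(C)C)C#C[Si](C)(C)C | intermediate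
18 | (5S,6E)-5-hydroxy-7-methyl-8-[(2R)-4-(4-methylpent-3-en-1-yl)-3-(trimethylsilyl)-2,5-dihydrofuran-2-yl]-1-(trimethylsilyl)oct-6-en-1-yn-3-one | CC(C)=CCCC1=C([C@@H](C/C(C)=C/[C@@H](O)CC(=O)C#C[Si](C)(C)C)OC1)[Si](C)(C)C | intermediate
19 | (5S,6E)-7-methyl-8-[(2R)-4-(4-methylpent-3-en-1-yl)-3-(trimethylsilyl)-2,5-dihydrofuran-2-yl]-3-oxo-1-(trimethylsilyl)oct-6-en-1-yn-5-yl acetate | CC(C)=CCCC1=C([C@@H](C/C(C)=C/[C@@H](OC(C)=O)CC(=O)C#C[Si](C)(C)C)OC1)[Si](C)(C)C | intermediate
20 | (5S,6E)-7-methyl-8-[(2R)-4-(4-methylpent-3-en-1-yl)-3-(trimethylsilyl)-2,5-dihydrofuran-2-yl]-3-oxooct-6-en-1-yn-5-yl acetate | CC(C)=CCCC1=C([C@@H](C/C(C)=C/[C@@H](OC(C)=O)CC(=O)C#C)OC1)[Si](C)(C)C | intermediate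
21 | (1S,2Z,6S,7E,10R)-6-acetoxy-10,18-epoxy-20-norverticilla-2,7,11-trien-4-one (bicyclo[9.3.1] core, C4 ketone, 2,5-dihydrofuran fused at C11=C12) | O=C1/C=C\[C@@H]2CCC3=C([C@@H](C/C(C)=C/[C@@H](OC(C)=O)C1)OC3)C2(C)C | intermediate
22 | (1S,6S,7E,10R)-6-acetoxy-10,18-epoxy-20-norverticilla-7,11-dien-4-one | O=C1CC[C@@H]2CCC3=C([C@@H](C/C(C)=C/[C@@H](OC(C)=O)C1)OC3)C2(C)C | intermediate
23 | (1R,6S,7E,10R)-6-acetoxy-10,18-epoxyverticilla-4(20),7,11-triene | C=C1CC[C@@H]2CCC3=C([C@@H](C/C(C)=C/[C@@H](OC(C)=O)C1)OC3)C2(C)C | intermediate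
24 | (1R,6S,7E,10R)-6-acetoxyverticilla-4(20),7,11-trien-18,10-olide | C=C1CC[C@@H]2CCC3=C([C@@H](C/C(C)=C/[C@@H](OC(C)=O)C1)OC3=O)C2(C)C | target

## Step count

Total: 17 steps (15 in the main line plus the two one-step reagent preparations, steps 4 and 10).
Longest linear sequence: 15 steps (1, 2, 3, 5, 6, 7, 8, 9, 11, 12, 13, 14, 15, 16, 17).

## Three steps most likely to fail

**Step 14 (cascade).** The ynone may stop after the first ring as the ene product, or the hindered ipso closure at C11 may be slow. The fallback splits the cascade and sets out from 20. With Me2AlCl (1.5 equiv, CH2Cl2, high dilution, −78 → 0 °C) the isopropylidene group adds to C2 and transfers an allylic hydrogen to C3 (Lewis-acid ene macrocyclisation). This gives the isolable 14-membered (2E)-enone with a C1 isopropenyl group and the intact silyl-dihydrofuran, monocyclic dienone F1. Its C1 epimers can be equilibrated with 1,8-diazabicyclo[5.4.0]undec-7-ene, because C1–H is γ to the enone and doubly allylic. F1 is then treated with HNTf2 (10 mol %, CH2Cl2, −40 °C): Markovnikov protonation of the isopropenyl group regenerates the C15 cation, which the alkenylsilane closes as in step 14 to the (2E) isomer of 21, bicyclic (2E)-enone F2. F2 is reduced with [(Ph3P)CuH]6 as in step 15 and comes back to the route at 22.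

**Step 17 (dihydrofuran to butenolide).** Chromate may attack other allylic positions or aromatise the ring. The fallback goes through the furan and sets out from 23. DDQ (benzene, rt) dehydrogenates the dihydrofuran to the 2,3,4-trisubstituted furan F3. Photo-oxygenation of F3 (O2, 5,10,15,20-tetraphenylporphyrin, hν, iPr2NEt, CH2Cl2, −78 °C) gives the endoperoxide; base removes the only ring hydrogen (on C18) to give the γ-hydroxybutenolide F4, with C18 as carbonyl and C10 as hemiketal. NaBH4 (MeOH, 0 °C, then dilute acid) reduces the ring-opened C10 keto carboxylate, and the hydroxy acid relactonises to 24. C10 is expected to follow C1 here, since hydride enters from the face away from the C2–C9 bridge and the strain-free bridged lactone is the 10R one.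

**Step 5 (vinylogous aldol on the hindered α-silyl enal).** The catalytic system may be too slow or poorly selective. The fallback sets C10 by reagent-controlled reduction and sets out from 8 and 10. BF3·OEt2 (CH2Cl2, −78 °C) promotes the vinylogous Mukaiyama aldol to the racemic alcohol F5. Dess–Martin periodinane oxidises F5 to the C10 ketone F6. Reduction of F6 with (S)-1-methyl-3,3-diphenyl-tetrahydro-1H,3H-pyrrolo[1,2-c][1,3,2]oxazaborole (20 mol %) and catecholborane (toluene, −78 °C) treats the tetrasubstituted alkenyl group as the large substituent and gives the 5R alcohol, which comes back to the route at 11.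

## Further compounds

F1 | step 14 | (2E,7E)-14-membered monocyclic enone from 20: C1–C2 bond formed, C1 isopropenyl, C4 ketone, C6 OAc, intact 3-(trimethylsilyl)-2,5-dihydrofuran (C1 epimers) | CC(=C)C1/C=C/C(=O)C[C@H](OC(C)=O)/C=C(C)/C[C@H]2OCC(CC1)=C2[Si](C)(C)C
F2 | step 14 | (1S,2E,6S,7E,10R)-6-acetoxy-10,18-epoxy-20-norverticilla-2,7,11-trien-4-one | O=C1/C=C/[C@@H]2CCC3=C([C@@H](C/C(C)=C/[C@@H](OC(C)=O)C1)OC3)C2(C)C
F3 | step 17 | (1R,6S,7E)-6-acetoxy-10,18-epoxyverticilla-4(20),7,10,12(18)-tetraene (furan) | C=C1CC[C@@H]2CCc3coc(C/C(C)=C/[C@@H](OC(C)=O)C1)c3C2(C)C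
F4 | step 17 | (1R,6S,7E)-6-acetoxy-10-hydroxyverticilla-4(20),7,11-trien-18,10-olide (C10 hemiketal epimers) | C=C1CC[C@@H]2CCC3=C(C(O)(C/C(C)=C/[C@@H](OC(C)=O)C1)OC3=O)C2(C)C
F5 | step 5 | ethyl (2E,6E)-7-{[(tert-butyldimethylsilyl)oxy]methyl}-5-hydroxy-3,11-dimethyl-6-(trimethylsilyl)dodeca-2,6,10-trienoate (racemic at C5) | CC(C)(C)[Si](C)(C)OC/C(CCC=C(C)C)=C(\C(O)C/C(C)=C/C(=O)OCC)[Si](C)(C)C
F6 | step 5 | ethyl (2E,6E)-7-{[(tert-butyldimethylsilyl)oxy]methyl}-3,11-dimethyl-5-oxo-6-(trimethylsilyl)dodeca-2,6,10-trienoate | CC(C)(C)[Si](C)(C)OC/C(CCC=C(C)C)=C(\C(=O)C/C(C)=C/C(=O)OCC)[Si](C)(C)C
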